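Readings and results are calculated with constants of no real substance; noise was put on by code.

24.1% of the starting material is found, by the readings, neither as starting material nor as ring at 40.0 s in the blue run, and the readings of the amber run, with less protic impurity, give 25.8% at that time. The charge c(starting material) of 0.0080 M times the blue share gives 0.00193 M, the missing amount: the concentration of charged starting material found in neither form.

| setting | blue | amber | gamma | epsilon | beta | delta |
|---|---|---|---|---|---|---|
| starting material | 0.0080 M | 0.0080 M | 0.0080 M | 0.015 M | 0.030 M | 0.060 M |
| protic impurity | 0.040 M | 0.030 M | 0.0600 M | 0.0600 M | 0.0600 M | 0.0600 M |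
| remark | run made earlier | run made earlier |  |  |  |  |
| time |  |  | 5.0 min | 5.0 min | 5.0 min | 5.0 min |

- blue (time / s: ring / %, starting material / %): 10.0: 25.4, 51.8; 15.0: 32.6, 43.4; 25.0: 43.2, 31.4; 40.0: 56.5, 19.4; 50.0: 62.9, 14.3; 60.0: 67.6, 11.0
- amber (time / s: ring / %, starting material / %): 10.0: 25.4, 50.2; 15.0: 31.3, 41.6; 25.0: 44.3, 31.9; 30.0: 49.3, 25.5; 40.0: 55.9, 18.3; 50.0: 61.1, 14.9; 60.0: 68.0, 9.3

(standard deviation of a reading: 1 percentage point)

- "hardly changes" means that all values lie within two and a half points (for a concentration: within two and a half percent of the largest)

* amount of ring at the end, in percent of the starting material charged for gamma, epsilon, beta, delta, in this order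
* the shape of the row from first to last (rises, then falls / hardly changes / rises all the way / falls all the way / falls, then rises)

Between 10.0 s and 60.0 s the readings of starting material in the blue run halve about every 22.4 s, much less than the 5.0 min allowed, so the reckoning here takes the ring in gamma at that time as its end value. The share shows no rise from amber to blue, so the reckoning here carries it unchanged to gamma's higher protic impurity and expects about 75.9% ring. Both earlier runs hold one charge, so they do not show how the missing amount moves with c(starting material), and this reckoning leaves the three higher charges open.

The forecast goes further. It reads the gap as “a fast, quickly exhausted loss” of fixed size and gives 76%, 87%, 94% and 97%, with the shape: rises all the way.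

The flasks give 77.6%, 73.0%, 64.7% and 52.8%, with the shape: falls all the way.

    starting material + protic impurity → quenched substrate (k = 0.0218 M⁻¹ s⁻¹)
    starting material ⇌ dormant form (K = 0.333, k = 0.0983 s⁻¹)
    ring ⇌ isomer of the product (K = 0.158, k = 0.0395 s⁻¹)
    starting material → ring (k = 0.0399 s⁻¹)
    2 starting material → open dimer (k = 0.513 M⁻¹ s⁻¹)
    starting material + open dimer → open trimer (k = 0.506 M⁻¹ s⁻¹)

The missing amount in gamma is 0.00179 M, close to the 0.00193 M read from the blue run. Of the charge in delta, 23.5% stands as open dimer and 13.4% as open trimer, each counted by the starting material it holds, against 6.57% and 0.633% in gamma. The missing amount in delta is 0.0283 M, which is 15.8 times that of gamma on a charge 7.50 times as large.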